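## Structural features

Isopoegin B is an isoflavone: a 4H-chromen-4-one (benzo ring A fused to pyranone ring C) that carries an aryl group, ring B, on C3. Ring A has a free 5-hydroxyl, peri to and hydrogen-bonded with the C4 carbonyl, and a 7-methoxy group. Ring B has hydroxyls at C2' and C4' and a 3-methylbut-2-enyl (prenyl) chain at C5', ortho to the 4'-hydroxyl. There is no stereocenter, so no two stereocenters stand next to each other and nothing has to be set or guarded against epimerization. The fragile parts are the prenyl group next to a phenol (acid can close it to a 2,2-dimethylchroman; oxidants and hydrogenation attack the olefin), the three free phenols, and C2 of the pyranone, which strong base opens. The real difficulty is regiochemical: one oxygen out of four must be the methyl ether, the prenyl group must sit on one defined ring B carbon, and the C3–C1' bond must be made beside a free 2'-hydroxyl. The feature exploited is that the 2'-oxygen lies where it could equally be bonded to C2. Moving the C2–O bond from O1 of ring C to O2' turns the isoflavone into an isomeric 3-aroylbenzofuran whose aroyl ring A is a symmetric 2,6-dihydroxy-4-methoxyphenyl group, so either ring A hydroxyl can close the pyranone.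

## Logic of the disconnections

**19 ⇒ 16.** The O1–C2 bond of ring C is cut and C2 is joined to the 2'-oxygen instead, which turns the pyranone into a furan; capping the three phenols as acetals gives 16 (17 and 18 lie on the way). The cut is made there because ring A becomes symmetric, so the question of which ring A oxygen ends as O1 disappears, and because every carbon–carbon bond of 19 is already present in 16. The gain is that the isoflavone problem becomes a benzofuran problem in which all phenols may be protected alike. The forward step must run the ring exchange toward the pyranone and must unmask three acetals with acid without harming the prenyl group. The three methoxymethyl groups of 16 are kept because they also direct the lithiation of ring A, survive a buffered palladium step and fall in one operation.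

**16 ⇒ 15.** The C3–C3a bond of the benzofuran is cut, leaving an aryl vinyl ether with two C–H bonds where the C–C bond was. No halogen or metal handle has to be carried, and the two aromatic halves are now held together only by an O–vinyl link. The forward oxidative cyclization must take the open ortho carbon (para to the acetal oxygen) and not the one squeezed between two oxygens, and it must leave the olefin and the acetals alone.

**15 ⇒ 14 + 7.** The vinyl C–O bond is cut. This splits the molecule into a ring B phenol and a ring A ynone of similar size, so the route is convergent. The forward conjugate addition must be a single O-addition at the alkyne terminus.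

**7 ⇒ 6 ⇒ 4 + 5, and 4 ⇒ 3 ⇒ 2 ⇒ 1.** The carbinol–alkyne bond and then the aryl–formyl bond are cut. The carbonyl carbon is thus placed by a metalation that the two acetal oxygens of 2 direct to the carbon between them, and the symmetric substitution of 1 is carried through unchanged. The lithiation must prefer that carbon over the two flanked by one acetal and the methoxy group, and the oxidation of 6 must be mild enough for a terminal ynone.

**14 ⇒ 13 ⇒ 12 + 11, and 12 ⇒ 10 ⇒ 9 ⇒ 8.** The aryl–prenyl bond is cut at the carbon that bears bromine in 8, so the halogen marks the prenyl position without ambiguity. The two oxygens are told apart by a temporary silyl group on the one para to bromine. The demands are site-selective monosilylation of 8 and attack of 12 on the primary carbon of 11.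

## Other disconnections considered

**Alternative 1:** The cut is the C4–C4a bond of ring C. In the forward sense the acid A1, a (Z)-3-aryloxy-2-arylacrylic acid with the 3,5-dimethoxyphenoxy group cis to the carboxyl, would be activated with trifluoroacetic anhydride or P2O5 in MeSO3H. Its acyl carbon would attack the arene ortho to the ether oxygen and should close chromone A2.

- In favour: the closure is a C–C bond formation that cannot revert, so the ring-against-ring equilibrium of the chosen plan does not arise. On this point the alternative is the better one. Ring A is symmetric at the decisive step, which is equal to the chosen plan.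
- Against: the strongly acidic, dehydrating medium excludes both the prenyl group and acetal protection. A2 therefore carries a bromine placeholder, two isopropyl ethers and a 5-methyl ether.
- End game from A2: a palladium-catalysed prenylation of a hindered, electron-rich aryl bromide (with the α/γ ambiguity of prenyl-metal reagents), then cleavage of the isopropyl ethers and of the 5-methyl ether beside an intact 7-methyl ether, with a boron halide in the presence of an ortho-prenyl phenol.
- A1 also needs a defined olefin geometry and is not quicker to make than 15.
- Comparison: on structure A2 is further from the target than 16. On mechanism an irreversible Friedel–Crafts acylation stands against a reversible hetero-Michael exchange. On step economy the chosen plan ends at the target in its key step, while this one needs at least three more steps.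

**Alternative 2:** The cut removes four bonds of ring B, which would be grown on chromone C3. In the forward sense the diazo ketone A3 would undergo Wolff rearrangement to a vinylketene, add the silyloxyalkyne A4 by [2+2] cycloaddition, open the cyclobutenone and close by 6π-electrocyclization and tautomerization to the phenol A5.

- In favour: the ring B pattern (free 2'-hydroxyl, silylated 4'-oxygen, 5'-prenyl) is written by the polarity of A4 and by the α-substituent of A3. No aromatic substitution regiochemistry, no transition metal and no acid are involved in building ring B. On regiochemical certainty for ring B this is the better plan, and the free 2'-hydroxyl arises directly.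
- Against: A3 is a delicate compound. An α-alkyl diazo ketone can undergo 1,2-hydrogen shift in competition with the Wolff rearrangement. The tethered prenyl olefin is placed for cyclopropanation or ketene cycloaddition. The chromone C2=C3 bond is itself a photoactive enone and a ketenophile.
- Assembling A3 (formylchromone, olefination, prenylated diazo ketone) should take more steps than 16.
- A5 still needs desilylation and acid removal of an acetal beside the prenyl group, so the acid exposure is equal to that of the chosen key step.
- Comparison: equal on the end-game hazard, better on programmed ring B regiochemistry, worse on access to the precursor, on chemoselectivity and on step count.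

**Alternative 3:** The cut takes O1–C8a and C4–C4a together. In the forward sense CsF would generate aryne A6 from an ortho-silyl aryl triflate. The enolate oxygen of the β-hydroxyacrylate A7 would add to the aryne carbon remote from the acetal oxygen, and the aryl anion formed beside that oxygen would attack the ester and expel methoxide, which should give A8.

- A correction to the regiochemistry: A8 requires 5-methoxy-3-(methoxymethoxy)benzyne, with the acetal oxygen on the carbon next to the triple bond and the methoxy group on the far meta carbon. The reverse placement would exchange the 5- and 7-substituents of the chromone.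
- In favour: this is the most convergent of the four plans, with two bonds and ring C formed in one operation. Conditions are mild, non-acidic and non-oxidative, and ring B is fully elaborated, prenyl included. The closure is irreversible, which is better than the chosen plan on the equilibrium question.
- Against: site selectivity rests on polarization of an unsymmetrical aryne, whereas the chosen plan has a symmetric ring A at the decisive moment (chosen plan better here). The enolate is ambident, so C-arylation or insertion into the C–C bond of the dicarbonyl tautomer may compete, and the aryl anion may be protonated before it acylates.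
- The trioxygenated aryne precursor needs several steps, and A8 needs a separate acid deprotection of three acetals beside the prenyl group, which is the same exposure as in the chosen key step but as one extra step.
- Comparison: roughly equal in total length, better in convergence and irreversibility, worse in regiochemical and chemoselective certainty.

Key step: step 11

## Route

Remark on the chemistry: compounds 6 and 18 carry stereocenters that are absent from the target. They are racemic (18 is cis-fused by ring strain; one enantiomer of the pair is drawn), so the route needs no stereocontrol.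

Step 1
Reactants: 1 5-methoxyresorcinol (5-methoxybenzene-1,3-diol)
Product: 2 1-methoxy-3,5-bis(methoxymethoxy)benzene
Conditions: MOMCl (2.4 equiv), i-Pr2NEt (3 equiv), CH2Cl2, 0 °C to rt
Reagents that add atoms: chloromethyl methyl ether (MOMCl), COCCl
Why: O-alkylation of both phenols by the α-chloro ether under amine base (acetal-type Williamson etherification); the aryl methyl ether is inert.

Step 2
Reactants: 2 1-methoxy-3,5-bis(methoxymethoxy)benzene
Product: 4 4-methoxy-2,6-bis(methoxymethoxy)benzaldehyde, via aryllithium 3 (not isolated)
Conditions: n-BuLi (1.1 equiv), THF, 0 °C; DMF, 0 °C to rt; then H2O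
Reagents that add atoms: N,N-dimethylformamide (DMF), CN(C)C=O
Why: Directed ortho-metalation at the carbon between the two methoxymethoxy groups (two chelating directors act together and outrank the methoxy group), then formylation of aryllithium 3 by the formamide.

Step 3
Reactants: 4 4-methoxy-2,6-bis(methoxymethoxy)benzaldehyde; 5 ethynylmagnesium bromide
Product: 6 1-[4-methoxy-2,6-bis(methoxymethoxy)phenyl]prop-2-yn-1-ol (racemic)
Conditions: HC≡CMgBr (0.5 M in THF, 1.5 equiv), THF, 0 °C; then aq. NH4Cl
Reagents that add atoms: ethynylmagnesium bromide (5), C#C[Mg]Br
Why: Grignard 1,2-addition of a small sp nucleophile to a hindered, non-enolizable aldehyde; the carbinol center is racemic and is removed in step 4.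

Step 4
Reactants: 6 1-[4-methoxy-2,6-bis(methoxymethoxy)phenyl]prop-2-yn-1-ol
Product: 7 1-[4-methoxy-2,6-bis(methoxymethoxy)phenyl]prop-2-yn-1-one
Conditions: activated MnO2 (15 equiv), CH2Cl2, rt
Reagents that add atoms: none
Why: MnO2 oxidation of a benzylic and propargylic alcohol on the solid surface under neutral conditions, which should leave the acetals and the terminal alkyne untouched.

Step 5
Reactants: 8 4-bromoresorcinol (4-bromobenzene-1,3-diol)
Product: 9 2-bromo-5-(triisopropylsilyloxy)phenol
Conditions: TIPSCl (1.05 equiv), imidazole (2.2 equiv), CH2Cl2, −20 to 0 °C
Reagents that add atoms: chlorotriisopropylsilane (TIPSCl), CC(C)[Si](Cl)(C(C)C)C(C)C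
Why: Sterically governed monosilylation; the bulky silyl chloride should take the hydroxyl para to bromine, because the other hydroxyl is flanked by the bromine atom.

Step 6
Reactants: 9 2-bromo-5-(triisopropylsilyloxy)phenol
Product: 10 [4-bromo-3-(methoxymethoxy)phenoxy]triisopropylsilane
Conditions: MOMCl (1.5 equiv), i-Pr2NEt (2 equiv), CH2Cl2, 0 °C to rt
Reagents that add atoms: chloromethyl methyl ether (MOMCl), COCCl
Why: Acetal-type O-alkylation of the remaining phenol; the amine base is too weak to shift the hindered silyl group between oxygens.

Step 7
Reactants: 10 [4-bromo-3-(methoxymethoxy)phenoxy]triisopropylsilane; 11 1-bromo-3-methylbut-2-ene (prenyl bromide)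
Product: 13 triisopropyl[3-(methoxymethoxy)-4-(3-methylbut-2-enyl)phenoxy]silane, via aryllithium 12 (not isolated)
Conditions: n-BuLi (1.05 equiv), THF, −78 °C; CuBr·SMe2 (10 mol%), then 11, −78 to 0 °C
Reagents that add atoms: 1-bromo-3-methylbut-2-ene (11), CC(C)=CCBr
Why: Bromine–lithium exchange gives aryllithium 12, held by the ortho acetal oxygen; copper-catalysed allylic substitution at the unhindered primary carbon of 11 should give the linear prenyl arene.

Step 8
Reactants: 13 triisopropyl[3-(methoxymethoxy)-4-(3-methylbut-2-enyl)phenoxy]silane
Product: 14 3-(methoxymethoxy)-4-(3-methylbut-2-enyl)phenol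
Conditions: Bu4NF (1.1 equiv), THF, 0 °C; then aq. NH4Cl
Reagents that add atoms: none
Why: Fluoride-driven cleavage of the aryl silyl ether (strong Si–F bond); acetal and olefin are inert to fluoride.

Step 9
Reactants: 14 3-(methoxymethoxy)-4-(3-methylbut-2-enyl)phenol; 7 1-[4-methoxy-2,6-bis(methoxymethoxy)phenyl]prop-2-yn-1-one
Product: 15 (E)-1-[4-methoxy-2,6-bis(methoxymethoxy)phenyl]-3-[3-(methoxymethoxy)-4-(3-methylbut-2-enyl)phenoxy]prop-2-en-1-one
Conditions: DABCO (10 mol%), CH2Cl2, 0 °C to rt
Reagents that add atoms: none
Why: Amine-catalysed oxa-Michael addition of a phenol to a terminal ynone; the open alkyne terminus is attacked and protonation of the allenolate should give the E vinylogous ester.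

Step 10
Reactants: 15 (E)-1-[4-methoxy-2,6-bis(methoxymethoxy)phenyl]-3-[3-(methoxymethoxy)-4-(3-methylbut-2-enyl)phenoxy]prop-2-en-1-one
Product: 16 [4-methoxy-2,6-bis(methoxymethoxy)phenyl][6-(methoxymethoxy)-5-(3-methylbut-2-enyl)-1-benzofuran-3-yl]methanone
Conditions: Pd(OAc)2 (10 mol%), PPh3 (10 mol%), AgOAc (2.5 equiv), K2CO3 (2.5 equiv), PhMe, 100 °C
Reagents that add atoms: none
Why: Palladium-catalysed intramolecular dehydrogenative coupling of a 3-aryloxy enone (oxidative Heck-type benzofuran synthesis): divalent palladium metalates the enone α-carbon and then the arene C–H ortho to the ether oxygen and para to the acetal oxygen, and reductive elimination forms C3–C3a. The other ortho carbon lies between two oxygens and is shielded; AgOAc returns zerovalent palladium to the divalent state and the carbonate keeps the medium non-acidic for the acetals.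

Step 11
Reactants: 16 [4-methoxy-2,6-bis(methoxymethoxy)phenyl][6-(methoxymethoxy)-5-(3-methylbut-2-enyl)-1-benzofuran-3-yl]methanone
Product: 19 isopoegin B (3-[2,4-dihydroxy-5-(3-methylbut-2-enyl)phenyl]-5-hydroxy-7-methoxy-4H-chromen-4-one), via triol 17 (not isolated), via fused acetal 18 (not isolated)
Conditions: HCl (ca. 1 M, from conc. aq. HCl) in MeOH, 45 °C
Reagents that add atoms: none
Why: Acid-catalysed acetal exchange with methanol removes the three methoxymethyl groups and gives triol 17. In 17 the furan C2=C3 bond is the enol-ether part of a vinylogous ester, so a ring A hydroxyl adds to C2 in a 6-endo-trig oxa-Michael closure (O1–C2 formed, ring C closed) to give the cis-fused acetal 18. Retro-oxa-Michael cleavage of the furan C2–O bond in 18 then releases the 2'-hydroxyl and leaves the pyranone; the two stereocenters of 18 are destroyed, so none has to be controlled. The closest known reaction type is the acid-triggered ring opening and recyclization of 3-(2-hydroxybenzoyl)benzofurans, unmasked from their ethers, to 2'-hydroxyisoflavones. The selectivity needed is the direction of the ring exchange: 19 should be favoured because the chromone is a coplanar cyclic vinylogous ester that keeps a chelated 5-hydroxyl, whereas the doubly ortho-substituted aroyl group of 17 is twisted, and the return path would begin with a slow 5-endo-trig addition. The symmetry of ring A makes its two hydroxyls equivalent, so only one isoflavone can form. Chemoselectivity toward the prenyl group rests on dilute acid in methanol at moderate temperature, the usual conditions for cleaving methoxymethyl ethers of prenylated phenols.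

## Compound list

1 | 5-methoxyresorcinol (5-methoxybenzene-1,3-diol) | COc1cc(O)cc(O)c1 | starting material
2 | 1-methoxy-3,5-bis(methoxymethoxy)benzene | COCOc1cc(OC)cc(OCOC)c1 | intermediate
3 | [4-methoxy-2,6-bis(methoxymethoxy)phenyl]lithium | [Li]c1c(OCOC)cc(OC)cc1OCOC | intermediate (not isolated)
4 | 4-methoxy-2,6-bis(methoxymethoxy)benzaldehyde | O=Cc1c(OCOC)cc(OC)cc1OCOC | intermediate
5 | ethynylmagnesium bromide | C#C[Mg]Br | starting material
6 | 1-[4-methoxy-2,6-bis(methoxymethoxy)phenyl]prop-2-yn-1-ol (racemic) | C#CC(O)c1c(OCOC)cc(OC)cc1OCOC | intermediate
7 | 1-[4-methoxy-2,6-bis(methoxymethoxy)phenyl]prop-2-yn-1-one | C#CC(=O)c1c(OCOC)cc(OC)cc1OCOC | intermediate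
8 | 4-bromoresorcinol (4-bromobenzene-1,3-diol) | Oc1ccc(Br)c(O)c1 | starting material
9 | 2-bromo-5-(triisopropylsilyloxy)phenol | Oc1cc(O[Si](C(C)C)(C(C)C)C(C)C)ccc1Br | intermediate
10 | [4-bromo-3-(methoxymethoxy)phenoxy]triisopropylsilane | COCOc1cc(O[Si](C(C)C)(C(C)C)C(C)C)ccc1Br | intermediate
11 | 1-bromo-3-methylbut-2-ene (prenyl bromide) | CC(C)=CCBr | starting material
12 | [2-(methoxymethoxy)-4-(triisopropylsilyloxy)phenyl]lithium | [Li]c1ccc(O[Si](C(C)C)(C(C)C)C(C)C)cc1OCOC | intermediate (not isolated)
13 | triisopropyl[3-(methoxymethoxy)-4-(3-methylbut-2-enyl)phenoxy]silane | COCOc1cc(O[Si](C(C)C)(C(C)C)C(C)C)ccc1CC=C(C)C | intermediate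
14 | 3-(methoxymethoxy)-4-(3-methylbut-2-enyl)phenol | COCOc1cc(O)ccc1CC=C(C)C | intermediate
15 | (E)-1-[4-methoxy-2,6-bis(methoxymethoxy)phenyl]-3-[3-(methoxymethoxy)-4-(3-methylbut-2-enyl)phenoxy]prop-2-en-1-one | COCOc1cc(OC)cc(OCOC)c1C(=O)/C=C/Oc1ccc(CC=C(C)C)c(OCOC)c1 | intermediate
16 | [4-methoxy-2,6-bis(methoxymethoxy)phenyl][6-(methoxymethoxy)-5-(3-methylbut-2-enyl)-1-benzofuran-3-yl]methanone | COCOc1cc(OC)cc(OCOC)c1C(=O)c2coc3cc(OCOC)c(CC=C(C)C)cc23 | intermediate (precursor of the key step)
17 | (2,6-dihydroxy-4-methoxyphenyl)[6-hydroxy-5-(3-methylbut-2-enyl)-1-benzofuran-3-yl]methanone | COc1cc(O)c(C(=O)c2coc3cc(O)c(CC=C(C)C)cc23)c(O)c1 | intermediate (not isolated)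
18 | cis-1,8-dihydroxy-3-methoxy-9-(3-methylbut-2-enyl)-5a,10b-dihydro-11H-benzofuro[2,3-b]chromen-11-one (racemic, one enantiomer drawn) | COc1cc(O)c2c(c1)O[C@@H]1Oc3cc(O)c(CC=C(C)C)cc3[C@@H]1C2=O | intermediate (not isolated)
19 | isopoegin B, 3-[2,4-dihydroxy-5-(3-methylbut-2-enyl)phenyl]-5-hydroxy-7-methoxy-4H-chromen-4-one | COc1cc(O)c2c(=O)c(-c3cc(CC=C(C)C)c(O)cc3O)coc2c1 | target

## Step count and risks

Total step count: 11. Longest linear sequence: 7 steps (8 to 19 through steps 5–8 and 9–11; the ring A branch, steps 1–4 and 9–11, is equally long).

**Step 11 (key step).** Most likely to go wrong: acid-promoted closure of the prenyl chain onto the neighbouring 4'-hydroxyl, or solvent addition across the olefin, while the last acetal is still being cleaved. The ring exchange may also stop short at an equilibrium mixture with 17, since the position of that equilibrium for this substitution pattern is not established.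
Fallback (sets out from 16, returns at 19): the deprotection is taken out of protic acid and the exchange is run as a separate operation. 16 is treated with TMSOTf and 2,2'-bipyridyl in MeCN at 0 °C, which should convert the three aryl acetals into [4-methoxy-2,6-bis(trimethylsilyloxy)phenyl][5-(3-methylbut-2-enyl)-6-(trimethylsilyloxy)-1-benzofuran-3-yl]methanone F1. Aqueous work-up hydrolyses F1 to 17, which is isolated in this variant. 17 is then warmed with catalytic pyridinium p-toluenesulfonate in MeCN (50 °C). No mineral acid or nucleophilic solvent then meets the prenyl group, and the approach to equilibrium can be followed on a defined compound.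

**Step 10.** Most likely to go wrong: loss of site control or diversion of the catalyst. This means metalation at the crowded carbon between the two oxygens, binding or oxidation of the prenyl olefin by divalent palladium, or acetal loss if acid builds up. Stoichiometric Pd(OAc)2 would be a change of conditions only.
Fallback (sets out from 14 and 7, returns at 16): the ring closure is fixed by a halogen and run with zerovalent palladium. 14 is iodinated with N-iodosuccinimide (CH2Cl2, −40 to 0 °C) at the open carbon ortho to the hydroxyl and para to the acetal oxygen, to give 2-iodo-5-(methoxymethoxy)-4-(3-methylbut-2-enyl)phenol F2. DABCO-catalysed addition of F2 to 7 gives (E)-3-[2-iodo-5-(methoxymethoxy)-4-(3-methylbut-2-enyl)phenoxy]-1-[4-methoxy-2,6-bis(methoxymethoxy)phenyl]prop-2-en-1-one F3. Intramolecular Heck-type cyclization of F3 (Pd(OAc)2, PPh3, Et3N, MeCN, 80 °C) should then give 16 with no regiochemical choice and no oxidant.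

**Step 7.** Most likely to go wrong: attack of 12 at the tertiary terminus of 11 (reverse-prenyl isomer), coupling of 12 with the 1-bromobutane formed in the exchange, or premature protonation of 12.
Fallback (sets out from 10, returns at 13): the side chain is built in two stages. 12 is generated as before and quenched with allyl bromide, which has two equivalent termini, to give triisopropyl[3-(methoxymethoxy)-4-(prop-2-enyl)phenoxy]silane F4. Cross-metathesis of F4 with excess 2-methylbut-2-ene (second-generation Grubbs catalyst RuCl2(=CHPh)(H2IMes)(PCy3), CH2Cl2, 40 °C) should give 13.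

**Step 5.** Most likely to go wrong: poor discrimination between the two hydroxyls of 8, or double silylation, so that the later acetal and prenyl groups end on the wrong oxygen pattern.
Fallback (replaces 8 by a symmetric diol, uses 11 as before, returns at 12 and hence 13): commercial resorcinol F5, used in excess, is monosilylated (TIPSCl, imidazole) to 3-(triisopropylsilyloxy)phenol F6. No site question arises because F5 is symmetric. F6 is converted with MOMCl and i-Pr2NEt into triisopropyl[3-(methoxymethoxy)phenoxy]silane F7. Directed ortho-metalation of F7 (n-BuLi, THF, 0 °C) is steered by the acetal oxygen to the carbon remote from the bulky silyloxy group and gives aryllithium 12, which is prenylated as in step 7.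

## Further compounds

F1 | step 11 | [4-methoxy-2,6-bis(trimethylsilyloxy)phenyl][5-(3-methylbut-2-enyl)-6-(trimethylsilyloxy)-1-benzofuran-3-yl]methanone | COc1cc(O[Si](C)(C)C)c(C(=O)c2coc3cc(O[Si](C)(C)C)c(CC=C(C)C)cc23)c(O[Si](C)(C)C)c1
F2 | step 10 | 2-iodo-5-(methoxymethoxy)-4-(3-methylbut-2-enyl)phenol | COCOc1cc(O)c(I)cc1CC=C(C)C
F3 | step 10 | (E)-3-[2-iodo-5-(methoxymethoxy)-4-(3-methylbut-2-enyl)phenoxy]-1-[4-methoxy-2,6-bis(methoxymethoxy)phenyl]prop-2-en-1-one | COCOc1cc(OC)cc(OCOC)c1C(=O)/C=C/Oc1cc(OCOC)c(CC=C(C)C)cc1I
F4 | step 7 | triisopropyl[3-(methoxymethoxy)-4-(prop-2-enyl)phenoxy]silane | COCOc1cc(O[Si](C(C)C)(C(C)C)C(C)C)ccc1CC=C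
F5 | step 5 | resorcinol (benzene-1,3-diol) | Oc1cccc(O)c1
F6 | step 5 | 3-(triisopropylsilyloxy)phenol | Oc1cccc(O[Si](C(C)C)(C(C)C)C(C)C)c1
F7 | step 5 | triisopropyl[3-(methoxymethoxy)phenoxy]silane | COCOc1cccc(O[Si](C(C)C)(C(C)C)C(C)C)c1
A1 | alternative 1 | (Z)-2-(5-bromo-2,4-diisopropoxyphenyl)-3-(3,5-dimethoxyphenoxy)acrylic acid | COc1cc(OC)cc(O/C=C(\C(=O)O)c2cc(Br)c(OC(C)C)cc2OC(C)C)c1
A2 | alternative 1 | 3-(5-bromo-2,4-diisopropoxyphenyl)-5,7-dimethoxy-4H-chromen-4-one | COc1cc(OC)c2c(=O)c(-c3cc(Br)c(OC(C)C)cc3OC(C)C)coc2c1
A3 | alternative 2 | (E)-4-diazo-1-[7-methoxy-5-(methoxymethoxy)-4-oxo-4H-chromen-3-yl]-7-methylocta-1,6-dien-3-one | COCOc1cc(OC)cc2occ(/C=C/C(=O)C(=[N+]=[N-])CC=C(C)C)c(=O)c12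
A4 | alternative 2 | (triisopropylsilyloxy)ethyne | C#CO[Si](C(C)C)(C(C)C)C(C)C
A5 | alternative 2 | 3-[2-hydroxy-5-(3-methylbut-2-enyl)-4-(triisopropylsilyloxy)phenyl]-7-methoxy-5-(methoxymethoxy)-4H-chromen-4-one | COc1cc(OCOC)c2c(=O)c(-c3cc(CC=C(C)C)c(O[Si](C(C)C)(C(C)C)C(C)C)cc3O)coc2c1
A6 | alternative 3 | 5-methoxy-3-(methoxymethoxy)benzyne (1,2-didehydro-5-methoxy-3-(methoxymethoxy)benzene) | COCOC1=CC(OC)=CC#C1
A7 | alternative 3 | methyl 2-[2,4-bis(methoxymethoxy)-5-(3-methylbut-2-enyl)phenyl]-3-hydroxyacrylate (enol form, geometry not fixed) | COC(=O)C(=CO)c1cc(CC=C(C)C)c(OCOC)cc1OCOC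
A8 | alternative 3 | 3-[2,4-bis(methoxymethoxy)-5-(3-methylbut-2-enyl)phenyl]-7-methoxy-5-(methoxymethoxy)-4H-chromen-4-one | COc1cc(OCOC)c2c(=O)c(-c3cc(CC=C(C)C)c(OCOC)cc3OCOC)coc2c1
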